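**Plan**

Locants follow the elemane skeleton: ring C5–C10; vinyl C1=C2 and methyl C14 on C10; C3/C4/C15 on C5; lactone oxygen on C6; C11/C12/C13 on C7; ester oxygen on C8; side chain C1'–C4'.
Retrosynthesis cuts, in this order: the C8–O ester bond (to acid 30), C11=C13 and the C15 oxidation level, the lactone bond C12–O6, the ring bond C7–C8, the chain bond C6–C7 and finally C5–C10.
Enabling feature: oxygen-bearing C8 is bonded to C7, the β-carbon of the C12 carbonyl, so C8 and C12 are 1,4-dioxygenated; a C8 acyl anion equivalent can add to a C7=C11 enoate and close the C5–C10 cyclohexane as its C8 ketone.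
Forward: the open chain is built first (C5–C10 by Ireland–Claisen rearrangement, C6–C7 by Nozaki–Hiyama–Kishi coupling), the carbocycle closes at C7–C8, the γ-lactone ring follows, and the side-chain ester is attached before the last oxidation and deprotection.
Stereochemistry: C5 and C10 from a chiral boron enolate in the Claisen step, C6 by Felkin–Anh addition, C7 by equatorial placement in the ring closure, C8 by equatorial hydride attack then Mitsunobu inversion, C3' from (S)-glyceraldehyde acetonide.

Key step: step 10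

Assumption: the (R,R)-bromoborane of step 3 is taken to induce the (2S,3S) sense in acid 8; if the sense proves opposite, the (S,S)-reagent is used instead and nothing else changes.

**Route**

Step 1
Reactants: 1 tert-butyl(but-3-yn-1-yloxy)dimethylsilane
Product: 4 (E)-5-[(tert-butyldimethylsilyl)oxy]-3-methylpent-2-en-1-ol, via alkenylalane 2 (not isolated), via lithium alanate 3 (not isolated)
Conditions: Me3Al, Cp2ZrCl2 (cat.), CH2Cl2, 0 °C → rt; n-BuLi, THF, −78 °C; (CH2O)n, −78 °C → rt; aq. work-up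
Reagents that add atoms: trimethylaluminium, C[Al](C)C; formaldehyde (as paraformaldehyde), C=O
Why: Zirconium-catalysed Negishi carboalumination adds methyl and aluminium syn across the terminal alkyne with methyl on the internal carbon, and hydroxymethylation of the derived alanate with formaldehyde retains the geometry, so the methyl group ends up cis to CH2OH in the (E)-allylic alcohol, while the silyl ether that will later become C8 tolerates the Lewis acids used here and in step 3.

Step 2
Reactants: 4 (E)-5-[(tert-butyldimethylsilyl)oxy]-3-methylpent-2-en-1-ol; 5 3-methylbut-2-enoyl chloride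
Product: 6 (E)-5-[(tert-butyldimethylsilyl)oxy]-3-methylpent-2-en-1-yl 3-methylbut-2-enoate
Conditions: pyridine, DMAP (cat.), CH2Cl2, 0 °C
Reagents that add atoms: none
Why: DMAP-catalysed acylation of a primary allylic alcohol by an acid chloride is routine, and any partial deconjugation of the acyl part is harmless because both double-bond isomers lead to the same dienolate in step 3.

Step 3
Reactants: 6 (E)-5-[(tert-butyldimethylsilyl)oxy]-3-methylpent-2-en-1-yl 3-methylbut-2-enoate
Product: 8 (2S,3S)-5-[(tert-butyldimethylsilyl)oxy]-3-ethenyl-3-methyl-2-(prop-1-en-2-yl)pentanoic acid, via boron ketene acetal 7 (not isolated)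
Conditions: (4R,5R)-2-bromo-1,3-bis{[3,5-bis(trifluoromethyl)phenyl]sulfonyl}-4,5-diphenyl-1,3,2-diazaborolidine, Et3N, toluene/hexane, −78 °C → 4 °C; aq. work-up
Reagents that add atoms: none
Why: In this enantioselective Ireland–Claisen rearrangement, γ-deprotonation of the boron-complexed senecioate should give dienyl ketene acetal 7 with the isopropenyl group cis to the allyloxy oxygen (the s-trans complex avoids the clash of the borane with the cis β-methyl group), and the chair with the (E)-allyl unit (C10 methyl axial) then sets C5 and C10 in the required relative sense while the C2-symmetric diazaborolidine selects one chair and thus the absolute configuration.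

Step 4
Reactants: 8 (2S,3S)-5-[(tert-butyldimethylsilyl)oxy]-3-ethenyl-3-methyl-2-(prop-1-en-2-yl)pentanoic acid
Product: 9 (2S,3S)-5-[(tert-butyldimethylsilyl)oxy]-3-ethenyl-3-methyl-2-(prop-1-en-2-yl)pentan-1-ol
Conditions: LiAlH4, THF, 0 °C → rt
Reagents that add atoms: none
Why: Hydride reduction of a carboxylic acid to the primary alcohol leaves the silyl ether, both alkenes and the two stereocentres untouched.

Step 5
Reactants: 9 (2S,3S)-5-[(tert-butyldimethylsilyl)oxy]-3-ethenyl-3-methyl-2-(prop-1-en-2-yl)pentan-1-ol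
Product: 10 (2S,3S)-5-[(tert-butyldimethylsilyl)oxy]-3-ethenyl-3-methyl-2-(prop-1-en-2-yl)pentanal
Conditions: Dess–Martin periodinane, NaHCO3, CH2Cl2, 0 °C; used crude
Reagents that add atoms: none
Why: The buffered Dess–Martin oxidation is neutral enough that the β,γ-unsaturated aldehyde, whose α-centre C5 is shielded by the neighbouring quaternary carbon, should neither epimerise nor move its double bond into conjugation.

Step 6
Reactants: 10 (2S,3S)-5-[(tert-butyldimethylsilyl)oxy]-3-ethenyl-3-methyl-2-(prop-1-en-2-yl)pentanal; 11 methyl (E)-3-iodoprop-2-enoate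
Product: 12 methyl (2E,4S,5S,6S)-8-[(tert-butyldimethylsilyl)oxy]-6-ethenyl-4-hydroxy-6-methyl-5-(prop-1-en-2-yl)oct-2-enoate
Conditions: CrCl2, NiCl2 (cat.), DMSO, rt
Reagents that add atoms: none
Why: In this Nozaki–Hiyama–Kishi coupling the carbon nucleophile generated from 11 at nickel and trivalent chromium adds only to the aldehyde under non-basic conditions with retention of the (E)-geometry, and it approaches anti to the quaternary C10 substituent past the small hydrogen (Felkin–Anh), which gives the (4S) carbinol, that is C6 of the target.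

Step 7
Reactants: 12 methyl (2E,4S,5S,6S)-8-[(tert-butyldimethylsilyl)oxy]-6-ethenyl-4-hydroxy-6-methyl-5-(prop-1-en-2-yl)oct-2-enoate
Product: 13 methyl (2E,4S,5S,6S)-4,8-bis[(tert-butyldimethylsilyl)oxy]-6-ethenyl-6-methyl-5-(prop-1-en-2-yl)oct-2-enoate
Conditions: TBSOTf, 2,6-lutidine, CH2Cl2, −78 → 0 °C
Reagents that add atoms: tert-butyldimethylsilyl trifluoromethanesulfonate, CC(C)(C)[Si](C)(C)OS(=O)(=O)C(F)(F)F
Why: The silyl triflate silylates even this hindered secondary allylic alcohol, and the resulting silyloxy group is a poor leaving group and stops lactol formation once C8 is an aldehyde.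

Step 8
Reactants: 13 methyl (2E,4S,5S,6S)-4,8-bis[(tert-butyldimethylsilyl)oxy]-6-ethenyl-6-methyl-5-(prop-1-en-2-yl)oct-2-enoate
Product: 14 methyl (2E,4S,5S,6S)-4-[(tert-butyldimethylsilyl)oxy]-6-ethenyl-8-hydroxy-6-methyl-5-(prop-1-en-2-yl)oct-2-enoate
Conditions: HF·pyridine, pyridine, THF, 0 °C
Reagents that add atoms: none
Why: Buffered HF·pyridine should remove the unhindered primary silyl ether much faster than the secondary one at C6, which is flanked by two branched carbons (selective desilylation).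

Step 9
Reactants: 14 methyl (2E,4S,5S,6S)-4-[(tert-butyldimethylsilyl)oxy]-6-ethenyl-8-hydroxy-6-methyl-5-(prop-1-en-2-yl)oct-2-enoate
Product: 15 methyl (2E,4S,5S,6S)-4-[(tert-butyldimethylsilyl)oxy]-6-ethenyl-6-methyl-8-oxo-5-(prop-1-en-2-yl)oct-2-enoate
Conditions: Dess–Martin periodinane, NaHCO3, CH2Cl2, 0 °C → rt
Reagents that add atoms: none
Why: Dess–Martin oxidation of the primary alcohol gives the C8 aldehyde, whose α-carbon C9 is a methylene next to a quaternary centre and so carries no stereochemical risk.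

Step 10
Reactants: 15 methyl (2E,4S,5S,6S)-4-[(tert-butyldimethylsilyl)oxy]-6-ethenyl-6-methyl-8-oxo-5-(prop-1-en-2-yl)oct-2-enoate
Product: 17 methyl 2-[(1S,2R,3S,4S)-2-[(tert-butyldimethylsilyl)oxy]-4-ethenyl-4-methyl-6-oxo-3-(prop-1-en-2-yl)cyclohexyl]acetate, via Breslow enaminol 16 (not isolated)
Conditions: 2-(pentafluorophenyl)-6,7-dihydro-5H-pyrrolo[2,1-c][1,2,4]triazol-2-ium tetrafluoroborate (20 mol %), KN(SiMe3)2 (20 mol %), toluene, 23 °C
Reagents that add atoms: none
Why: Deprotonation of the triazolium salt gives the carbene, which adds to the C8 aldehyde and after proton transfer forms the nucleophilic enaminol 16; its conjugate addition to C7 of the (E)-enoate makes the C7–C8 bond, and proton transfer with loss of the carbene leaves the C8 ketone 1,4 to the C12 ester. The closest known reaction is the carbene-catalysed intramolecular Stetter reaction of aliphatic aldehydes tethered to β-substituted enoates, used here at the demanding six-membered end of its scope. The cyclohexanone closes 6-exo-trig through a chair in which the C5 isopropenyl and C6 silyloxy groups are equatorial, helped by the quaternary C10 in the tether (Thorpe–Ingold effect). The one new stereocentre, C7, is under substrate control: the acetate arm is placed equatorial, trans to the C6 oxygen, and because C7 is α to the new ketone a minor epimer can drain to this all-equatorial isomer by enolisation. The step needs conjugate addition of the acyl anion equivalent to outrun aldol or benzoin-type self-condensation and must not expel the β-silyloxy group; the intramolecular five-atom tether, the hindered neopentyl-type aldehyde and the use of only catalytic base secure this.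

Step 11
Reactants: 17 methyl 2-[(1S,2R,3S,4S)-2-[(tert-butyldimethylsilyl)oxy]-4-ethenyl-4-methyl-6-oxo-3-(prop-1-en-2-yl)cyclohexyl]acetate
Product: 19 (3aS,6S,7S,7aR)-6-ethenyl-6-methyl-7-(prop-1-en-2-yl)hexahydro-1-benzofuran-2,4-dione, via hydroxy ester 18 (not isolated)
Conditions: aq. HF, MeCN, 0 °C → rt; then camphorsulfonic acid (cat.), CH2Cl2, rt
Reagents that add atoms: none
Why: Acidic fluoride cleaves the secondary silyl ether without the base that would trigger retro-aldol or β-elimination of the β-hydroxy ketone, and the freed C6 hydroxyl, the only one present, closes the trans-fused five-membered lactone ring on the C12 ester by acid-catalysed lactonisation with retention at C6 and C7.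

Step 12
Reactants: 19 (3aS,6S,7S,7aR)-6-ethenyl-6-methyl-7-(prop-1-en-2-yl)hexahydro-1-benzofuran-2,4-dione
Product: 20 (3aR,4R,6S,7S,7aR)-6-ethenyl-4-hydroxy-6-methyl-7-(prop-1-en-2-yl)hexahydro-1-benzofuran-2(3H)-one
Conditions: LiBH(s-Bu)3, THF, −78 °C; AcOH quench at −78 °C
Reagents that add atoms: none
Why: The bulky trialkylborohydride attacks the chair cyclohexanone along the equatorial trajectory from the α-face, the axial path being blocked by the syn-axial C10 methyl group, so the axial 8β-alcohol should form while the lactone survives at −78 °C and the cold acidic quench prevents translactonisation.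

Step 13
Reactants: 20 (3aR,4R,6S,7S,7aR)-6-ethenyl-4-hydroxy-6-methyl-7-(prop-1-en-2-yl)hexahydro-1-benzofuran-2(3H)-one
Product: 21 (3aS,4R,6S,7S,7aR)-6-ethenyl-6-methyl-7-(prop-1-en-2-yl)-4-[(trimethylsilyl)oxy]hexahydro-1-benzofuran-2(3H)-one
Conditions: TMSOTf, 2,6-lutidine, CH2Cl2, −78 °C
Reagents that add atoms: trimethylsilyl trifluoromethanesulfonate, C[Si](C)(C)OS(=O)(=O)C(F)(F)F
Why: Silylation of the hindered axial alcohol with the silyl triflate masks it for the enolate chemistry of step 14, where a free 8β-alkoxide cis to the lactone arm could translactonise to the C8 lactone.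

Step 14
Reactants: 21 (3aS,4R,6S,7S,7aR)-6-ethenyl-6-methyl-7-(prop-1-en-2-yl)-4-[(trimethylsilyl)oxy]hexahydro-1-benzofuran-2(3H)-one
Product: 25 (3aR,4R,6S,7S,7aR)-6-ethenyl-4-hydroxy-6-methyl-3-methylidene-7-(prop-1-en-2-yl)hexahydro-1-benzofuran-2(3H)-one, via Mannich base 22 (not isolated), via methiodide 23 (not isolated), via silyl ether 24 (not isolated)
Conditions: LiN(i-Pr)2, THF, −78 °C; Me2N=CH2+ I−, −78 °C → rt; MeI, MeOH, rt; aq. NaHCO3, CH2Cl2; 1 M HCl, THF, 0 °C
Reagents that add atoms: N,N-dimethylmethyleneiminium iodide (Eschenmoser's salt), C=[N+](C)C.[I-]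
Why: In this Eschenmoser α-methylenation the lithium enolate at C11 (the only enolisable position) is aminomethylated, the amine is quaternised and the salt undergoes base-induced β-elimination to the exocyclic alkene, after which the acidic work-up hydrolyses the labile trimethylsilyl ether.

Step 15
Reactants: 26 (S)-2,2-dimethyl-1,3-dioxolane-4-carbaldehyde
Product: 27 1-[(4S)-2,2-dimethyl-1,3-dioxolan-4-yl]ethan-1-ol (both carbinol epimers)
Conditions: MeMgBr, THF, −78 °C
Reagents that add atoms: methylmagnesium bromide, C[Mg]Br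
Why: Grignard addition to the aldehyde at low temperature leaves the α-alkoxy stereocentre intact, and the new carbinol centre is of no consequence because it is oxidised in step 16.

Step 16
Reactants: 27 1-[(4S)-2,2-dimethyl-1,3-dioxolan-4-yl]ethan-1-ol
Product: 28 1-[(4S)-2,2-dimethyl-1,3-dioxolan-4-yl]ethan-1-one
Conditions: Dess–Martin periodinane, NaHCO3, CH2Cl2, 0 °C → rt
Reagents that add atoms: none
Why: Buffered Dess–Martin oxidation converts both epimers into the single methyl ketone without acid or base strong enough to open the acetonide or epimerise the α-alkoxy centre.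

Step 17
Reactants: 28 1-[(4S)-2,2-dimethyl-1,3-dioxolan-4-yl]ethan-1-one
Product: 29 1-[(4S)-2,2-dimethyl-1,3-dioxolan-4-yl]ethenyl trifluoromethanesulfonate
Conditions: KN(SiMe3)2, THF, −78 °C; PhNTf2, −78 → 0 °C
Reagents that add atoms: N-phenylbis(trifluoromethanesulfonimide), O=S(=O)(N(c1ccccc1)S(=O)(=O)C(F)(F)F)C(F)(F)F
Why: Kinetic deprotonation by the bulky amide at −78 °C takes the methyl group rather than the α-alkoxy methine, and O-sulfonylation of that enolate gives the 1-substituted vinyl triflate with the stereocentre untouched (enol triflate formation).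

Step 18
Reactants: 29 1-[(4S)-2,2-dimethyl-1,3-dioxolan-4-yl]ethenyl trifluoromethanesulfonate
Product: 30 2-[(4R)-2,2-dimethyl-1,3-dioxolan-4-yl]prop-2-enoic acid
Conditions: Pd(OAc)2 (cat.), dppf, CO (1 atm), KOAc, DMF, 60 °C; aq. work-up at pH 4
Reagents that add atoms: carbon monoxide, [C-]#[O+]; potassium acetate, CC(=O)[O-].[K+] (source of the second carboxyl oxygen)
Why: In this palladium-catalysed hydroxycarbonylation of an enol triflate, zerovalent palladium formed in situ inserts into the C–O bond, takes up CO and passes the acyl group to acetate, so the α-substituted acrylic acid results after work-up with the dioxolane stereocentre as a spectator (its descriptor changes to R only through the priority rules).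

Step 19
Reactants: 25 (3aR,4R,6S,7S,7aR)-6-ethenyl-4-hydroxy-6-methyl-3-methylidene-7-(prop-1-en-2-yl)hexahydro-1-benzofuran-2(3H)-one; 30 2-[(4R)-2,2-dimethyl-1,3-dioxolan-4-yl]prop-2-enoic acid
Product: 31 (3aR,4S,6S,7S,7aR)-6-ethenyl-6-methyl-3-methylidene-2-oxo-7-(prop-1-en-2-yl)octahydro-1-benzofuran-4-yl 2-[(4R)-2,2-dimethyl-1,3-dioxolan-4-yl]prop-2-enoate
Conditions: PPh3 and diisopropyl azodicarboxylate premixed at 0 °C, then 30 and 25, toluene, 0 °C → rt
Reagents that add atoms: none
Why: In this Mitsunobu esterification the axial 8β-hydroxyl is activated at phosphorus and displaced by the carboxylate of 30 in an SN2 reaction along the open equatorial trajectory, which inverts C8 to the equatorial 8α-ester of the target, and premixing the phosphine with the azodicarboxylate keeps free phosphine away from the α-methylene lactone.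

Step 20
Reactants: 31 (3aR,4S,6S,7S,7aR)-6-ethenyl-6-methyl-3-methylidene-2-oxo-7-(prop-1-en-2-yl)octahydro-1-benzofuran-4-yl 2-[(4R)-2,2-dimethyl-1,3-dioxolan-4-yl]prop-2-enoate
Product: 33 (3aR,4S,6S,7R,7aR)-6-ethenyl-6-methyl-3-methylidene-2-oxo-7-(3-oxoprop-1-en-2-yl)octahydro-1-benzofuran-4-yl 2-[(4R)-2,2-dimethyl-1,3-dioxolan-4-yl]prop-2-enoate, via allylic alcohol 32 (not isolated)
Conditions: SeO2 (cat.), t-BuOOH, CH2Cl2, rt; filter; MnO2, CH2Cl2, rt
Reagents that add atoms: selenium dioxide, O=[Se]=O; tert-butyl hydroperoxide, CC(C)(C)OO (terminal oxygen source)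
Why: Allylic oxidation with SeO2 (ene reaction then [2,3]-sigmatropic shift) is confined to the only electron-rich alkene with allylic hydrogens, the isopropenyl group, and takes its methyl group rather than the hindered C5 methine, after which MnO2 carries the primary allylic alcohol on to the enal without touching the other functions.

Step 21
Reactants: 33 (3aR,4S,6S,7R,7aR)-6-ethenyl-6-methyl-3-methylidene-2-oxo-7-(3-oxoprop-1-en-2-yl)octahydro-1-benzofuran-4-yl 2-[(4R)-2,2-dimethyl-1,3-dioxolan-4-yl]prop-2-enoate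
Product: 34 (3aR,4S,6S,7R,7aR)-6-ethenyl-6-methyl-3-methylidene-2-oxo-7-(3-oxoprop-1-en-2-yl)octahydro-1-benzofuran-4-yl (3R)-3,4-dihydroxy-2-methylidenebutanoate (CNP0204284.1)
Conditions: AcOH/H2O (4:1), 40 °C; neutral work-up
Reagents that add atoms: none
Why: Acid-catalysed hydrolysis of the isopropylidene acetal frees the side-chain diol under conditions mild enough for the enal, both acrylate units and the lactone, and the neutral work-up avoids base-induced lactonisation of the side chain.

**Compound list**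

1 | tert-butyl(but-3-yn-1-yloxy)dimethylsilane | C#CCCO[Si](C)(C)C(C)(C)C | starting material
2 | (E)-[4-(tert-butyldimethylsilyloxy)-2-methylbut-1-en-1-yl]dimethylalane | C[Al](C)/C=C(\C)CCO[Si](C)(C)C(C)(C)C | intermediate (not isolated)
3 | lithium butyl[(E)-4-(tert-butyldimethylsilyloxy)-2-methylbut-1-en-1-yl]dimethylalanate | [Li+].CCCC[Al-](C)(C)/C=C(\C)CCO[Si](C)(C)C(C)(C)C | intermediate (not isolated)
4 | (E)-5-[(tert-butyldimethylsilyl)oxy]-3-methylpent-2-en-1-ol | OC/C=C(\C)CCO[Si](C)(C)C(C)(C)C | intermediate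
5 | 3-methylbut-2-enoyl chloride | CC(C)=CC(=O)Cl | starting material
6 | (E)-5-[(tert-butyldimethylsilyl)oxy]-3-methylpent-2-en-1-yl 3-methylbut-2-enoate | CC(C)=CC(=O)OC/C=C(\C)CCO[Si](C)(C)C(C)(C)C | intermediate
7 | boron ketene acetal of 6: O-[(4R,5R)-diazaborolidin-2-yl] dienyl ketene acetal, isopropenyl cis to the allyloxy oxygen | C=C(C)/C=C(/OB1N(S(=O)(=O)c2cc(cc(c2)C(F)(F)F)C(F)(F)F)[C@H](c2ccccc2)[C@@H](c2ccccc2)N1S(=O)(=O)c1cc(cc(c1)C(F)(F)F)C(F)(F)F)OC/C=C(\C)CCO[Si](C)(C)C(C)(C)C | intermediate (not isolated)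
8 | (2S,3S)-5-[(tert-butyldimethylsilyl)oxy]-3-ethenyl-3-methyl-2-(prop-1-en-2-yl)pentanoic acid | CC(C)(C)[Si](C)(C)OCC[C@@](C)(C=C)[C@H](C(C)=C)C(=O)O | intermediate
9 | (2S,3S)-5-[(tert-butyldimethylsilyl)oxy]-3-ethenyl-3-methyl-2-(prop-1-en-2-yl)pentan-1-ol | CC(C)(C)[Si](C)(C)OCC[C@@](C)(C=C)[C@H](C(C)=C)CO | intermediate
10 | (2S,3S)-5-[(tert-butyldimethylsilyl)oxy]-3-ethenyl-3-methyl-2-(prop-1-en-2-yl)pentanal | CC(C)(C)[Si](C)(C)OCC[C@@](C)(C=C)[C@H](C(C)=C)C=O | intermediate
11 | methyl (E)-3-iodoprop-2-enoate | COC(=O)/C=C/I | starting material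
12 | methyl (2E,4S,5S,6S)-8-[(tert-butyldimethylsilyl)oxy]-6-ethenyl-4-hydroxy-6-methyl-5-(prop-1-en-2-yl)oct-2-enoate | CC(C)(C)[Si](C)(C)OCC[C@@](C)(C=C)[C@H](C(C)=C)[C@@H](O)/C=C/C(=O)OC | intermediate
13 | methyl (2E,4S,5S,6S)-4,8-bis[(tert-butyldimethylsilyl)oxy]-6-ethenyl-6-methyl-5-(prop-1-en-2-yl)oct-2-enoate | CC(C)(C)[Si](C)(C)OCC[C@@](C)(C=C)[C@H](C(C)=C)[C@@H](O[Si](C)(C)C(C)(C)C)/C=C/C(=O)OC | intermediate
14 | methyl (2E,4S,5S,6S)-4-[(tert-butyldimethylsilyl)oxy]-6-ethenyl-8-hydroxy-6-methyl-5-(prop-1-en-2-yl)oct-2-enoate | OCC[C@@](C)(C=C)[C@H](C(C)=C)[C@@H](O[Si](C)(C)C(C)(C)C)/C=C/C(=O)OC | intermediate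
15 | methyl (2E,4S,5S,6S)-4-[(tert-butyldimethylsilyl)oxy]-6-ethenyl-6-methyl-8-oxo-5-(prop-1-en-2-yl)oct-2-enoate | O=CC[C@@](C)(C=C)[C@H](C(C)=C)[C@@H](O[Si](C)(C)C(C)(C)C)/C=C/C(=O)OC | intermediate (key-step precursor)
16 | Breslow enaminol of 15 (carbene adduct at C8; enol geometry not defined) | OC(C[C@@](C)(C=C)[C@H](C(C)=C)[C@@H](O[Si](C)(C)C(C)(C)C)/C=C/C(=O)OC)=C1N(c2c(F)c(F)c(F)c(F)c2F)N=C2CCCN12 | intermediate (not isolated)
17 | methyl 2-[(1S,2R,3S,4S)-2-[(tert-butyldimethylsilyl)oxy]-4-ethenyl-4-methyl-6-oxo-3-(prop-1-en-2-yl)cyclohexyl]acetate | C=C[C@]1(C)CC(=O)[C@@H](CC(=O)OC)[C@H](O[Si](C)(C)C(C)(C)C)[C@H]1C(C)=C | intermediate (key-step product)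
18 | methyl 2-[(1S,2R,3S,4S)-4-ethenyl-2-hydroxy-4-methyl-6-oxo-3-(prop-1-en-2-yl)cyclohexyl]acetate | C=C[C@]1(C)CC(=O)[C@@H](CC(=O)OC)[C@H](O)[C@H]1C(C)=C | intermediate (not isolated)
19 | (3aS,6S,7S,7aR)-6-ethenyl-6-methyl-7-(prop-1-en-2-yl)hexahydro-1-benzofuran-2,4-dione | C=C[C@]1(C)CC(=O)[C@H]2CC(=O)O[C@@H]2[C@H]1C(C)=C | intermediate
20 | (3aR,4R,6S,7S,7aR)-6-ethenyl-4-hydroxy-6-methyl-7-(prop-1-en-2-yl)hexahydro-1-benzofuran-2(3H)-one (8β-alcohol) | C=C[C@]1(C)C[C@@H](O)[C@H]2CC(=O)O[C@@H]2[C@H]1C(C)=C | intermediate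
21 | (3aS,4R,6S,7S,7aR)-6-ethenyl-6-methyl-7-(prop-1-en-2-yl)-4-[(trimethylsilyl)oxy]hexahydro-1-benzofuran-2(3H)-one | C=C[C@]1(C)C[C@@H](O[Si](C)(C)C)[C@H]2CC(=O)O[C@@H]2[C@H]1C(C)=C | intermediate
22 | 3-[(dimethylamino)methyl] derivative of 21 (C11 epimers) | C=C[C@]1(C)C[C@@H](O[Si](C)(C)C)[C@H]2C(CN(C)C)C(=O)O[C@@H]2[C@H]1C(C)=C | intermediate (not isolated)
23 | N-methyl ammonium iodide of 22 | C=C[C@]1(C)C[C@@H](O[Si](C)(C)C)[C@H]2C(C[N+](C)(C)C)C(=O)O[C@@H]2[C@H]1C(C)=C.[I-] | intermediate (not isolated)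
24 | 4-O-trimethylsilyl ether of 25 | C=C[C@]1(C)C[C@@H](O[Si](C)(C)C)[C@H]2C(=C)C(=O)O[C@@H]2[C@H]1C(C)=C | intermediate (not isolated)
25 | (3aR,4R,6S,7S,7aR)-6-ethenyl-4-hydroxy-6-methyl-3-methylidene-7-(prop-1-en-2-yl)hexahydro-1-benzofuran-2(3H)-one | C=C[C@]1(C)C[C@@H](O)[C@H]2C(=C)C(=O)O[C@@H]2[C@H]1C(C)=C | intermediate
26 | (S)-2,2-dimethyl-1,3-dioxolane-4-carbaldehyde | O=C[C@@H]1COC(C)(C)O1 | starting material
27 | 1-[(4S)-2,2-dimethyl-1,3-dioxolan-4-yl]ethan-1-ol (both carbinol epimers) | CC(O)[C@@H]1COC(C)(C)O1 | intermediate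
28 | 1-[(4S)-2,2-dimethyl-1,3-dioxolan-4-yl]ethan-1-one | CC(=O)[C@@H]1COC(C)(C)O1 | intermediate
29 | 1-[(4S)-2,2-dimethyl-1,3-dioxolan-4-yl]ethenyl trifluoromethanesulfonate | C=C(OS(=O)(=O)C(F)(F)F)[C@@H]1COC(C)(C)O1 | intermediate
30 | 2-[(4R)-2,2-dimethyl-1,3-dioxolan-4-yl]prop-2-enoic acid | C=C(C(=O)O)[C@@H]1COC(C)(C)O1 | intermediate
31 | (3aR,4S,6S,7S,7aR)-6-ethenyl-6-methyl-3-methylidene-2-oxo-7-(prop-1-en-2-yl)octahydro-1-benzofuran-4-yl 2-[(4R)-2,2-dimethyl-1,3-dioxolan-4-yl]prop-2-enoate | C=C[C@]1(C)C[C@H](OC(=O)C(=C)[C@@H]3COC(C)(C)O3)[C@H]2C(=C)C(=O)O[C@@H]2[C@H]1C(C)=C | intermediate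
32 | C15 allylic alcohol of 31 (7-(3-hydroxyprop-1-en-2-yl) analogue, 7R) | C=C[C@]1(C)C[C@H](OC(=O)C(=C)[C@@H]3COC(C)(C)O3)[C@H]2C(=C)C(=O)O[C@@H]2[C@H]1C(=C)CO | intermediate (not isolated)
33 | (3aR,4S,6S,7R,7aR)-6-ethenyl-6-methyl-3-methylidene-2-oxo-7-(3-oxoprop-1-en-2-yl)octahydro-1-benzofuran-4-yl 2-[(4R)-2,2-dimethyl-1,3-dioxolan-4-yl]prop-2-enoate | C=C[C@]1(C)C[C@H](OC(=O)C(=C)[C@@H]3COC(C)(C)O3)[C@H]2C(=C)C(=O)O[C@@H]2[C@H]1C(=C)C=O | intermediate
34 | (3aR,4S,6S,7R,7aR)-6-ethenyl-6-methyl-3-methylidene-2-oxo-7-(3-oxoprop-1-en-2-yl)octahydro-1-benzofuran-4-yl (3R)-3,4-dihydroxy-2-methylidenebutanoate | C=C[C@]1(C)C[C@H](OC(=O)C(=C)[C@@H](O)CO)[C@H]2C(=C)C(=O)O[C@@H]2[C@H]1C(=C)C=O | target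

**Step count and risks**

Total: 21 steps. Longest linear sequence: 17 steps (steps 1–14 and 19–21, from 1); the side-chain acid 30 takes 4 steps (15–18).

Steps most likely to fail:

1. Step 10. The enaminol may be consumed by aldol or benzoin-type self-condensation, or may not add to the hindered β-branched enoate, and base may expel the β-silyloxy group from the product. The fallback makes the same C7–C8 bond by radical chemistry, setting out from 15 and returning at 17. Pinnick oxidation of 15 (NaClO2, NaH2PO4, 2-methylbut-2-ene, t-BuOH/H2O) gives the C8 carboxylic acid F1. Diphenyl diselenide and PBu3 convert it into the Se-phenyl selenoester F2. Bu3SnH with AIBN (benzene, 80 °C, slow addition) generates the nucleophilic acyl radical, which closes 6-exo-trig onto C7 of the electron-poor enoate and gives ketone 17 after hydrogen transfer.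

2. Step 3. Facial discrimination by the chiral boron enolate may be insufficient for this dienolate, or the Lewis-acidic boron reagent may erode the silyl ether. The fallback takes the absolute configuration from a resolution instead, setting out from 6 and returning at 8. Soft enolisation of 6 with (c-C6H11)2BOTf and Et3N gives the achiral dicyclohexylboron ketene acetal F3, which rearranges through the same chair to the racemic acid F4 of the same relative configuration. Crystallisation with 1-phenylethylamine (whichever enantiomer gives the less soluble salt of the (2S,3S)-acid) gives the diastereomerically pure ammonium salt F5, and acidification returns 8.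

3. Step 19. The activated axial alcohol may lose the C7 proton to give an alkene instead of being displaced, or the phosphine may add to the α-methylene lactone. The fallback avoids substitution at C8, setting out from 19 and returning at 31. Electron-transfer reduction of 19 with SmI2 in THF/H2O should give the thermodynamically preferred equatorial 8α-alcohol F6 and spare the five-membered lactone. Silylation as in step 13 gives the trimethylsilyl ether F7. The methylenation sequence of step 14 then leads through the Mannich base F8, its methiodide F9 and the silyl ether F10 to the 8α-hydroxy α-methylene lactone F11. Yamaguchi esterification of F11 with acid 30 (2,4,6-trichlorobenzoyl chloride, Et3N, then DMAP, toluene) acylates with retention and gives 31.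

**Further compounds**

F1 | step 10 | C8 carboxylic acid from 15 (CHO → CO2H, stereocentres as in 15) | OC(=O)C[C@@](C)(C=C)[C@H](C(C)=C)[C@@H](O[Si](C)(C)C(C)(C)C)/C=C/C(=O)OC
F2 | step 10 | Se-phenyl selenoester of F1 | O=C([Se]c1ccccc1)C[C@@](C)(C=C)[C@H](C(C)=C)[C@@H](O[Si](C)(C)C(C)(C)C)/C=C/C(=O)OC
F3 | step 3 | dicyclohexylboron ketene acetal of 6 (isopropenyl cis to the allyloxy oxygen) | C=C(C)/C=C(/OB(C1CCCCC1)C1CCCCC1)OC/C=C(\C)CCO[Si](C)(C)C(C)(C)C
F4 | step 3 | racemic acid, (2S,3S) and (2R,3R) enantiomers of 8 | CC(C)(C)[Si](C)(C)OCC[C@@](C)(C=C)[C@H](C(C)=C)C(=O)O.CC(C)(C)[Si](C)(C)OCC[C@](C)(C=C)[C@@H](C(C)=C)C(=O)O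
F5 | step 3 | 1-phenylethylammonium salt of (2S,3S)-8 (one enantiomer of the amine, drawn without its configuration) | CC(C)(C)[Si](C)(C)OCC[C@@](C)(C=C)[C@H](C(C)=C)C(=O)[O-].CC([NH3+])c1ccccc1
F6 | step 19 | 8α-alcohol, C8 epimer of 20 | C=C[C@]1(C)C[C@H](O)[C@H]2CC(=O)O[C@@H]2[C@H]1C(C)=C
F7 | step 19 | trimethylsilyl ether of F6 | C=C[C@]1(C)C[C@H](O[Si](C)(C)C)[C@H]2CC(=O)O[C@@H]2[C@H]1C(C)=C
F8 | step 19 | 3-[(dimethylamino)methyl] derivative of F7 (C11 epimers) | C=C[C@]1(C)C[C@H](O[Si](C)(C)C)[C@H]2C(CN(C)C)C(=O)O[C@@H]2[C@H]1C(C)=C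
F9 | step 19 | N-methyl ammonium iodide of F8 | C=C[C@]1(C)C[C@H](O[Si](C)(C)C)[C@H]2C(C[N+](C)(C)C)C(=O)O[C@@H]2[C@H]1C(C)=C.[I-]
F10 | step 19 | trimethylsilyl ether of F11 | C=C[C@]1(C)C[C@H](O[Si](C)(C)C)[C@H]2C(=C)C(=O)O[C@@H]2[C@H]1C(C)=C
F11 | step 19 | 8α-hydroxy α-methylene lactone, C8 epimer of 25 | C=C[C@]1(C)C[C@H](O)[C@H]2C(=C)C(=O)O[C@@H]2[C@H]1C(C)=C
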